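**Retrosynthetic overview**

1. Feature on which the route rests: in ring A the C2–C3 bond joins the O-benzylic C2 (bearing 4-hydroxyphenyl) to the diarylmethine C3, whose benzo ring has oxygen on both carbons next to C3a (O1 on C7a, OH on C4). Ring B repeats this motif in the mirror-image sense.
2. 25 ⇒ 24 (cleave seven methyl ethers) ⇒ 22 + 4-methoxystyrene (Heck, C6–vinyl bond) ⇒ 20 (C2 epimerisation with loss of the 4-methoxybenzyl ether).
3. 20 ⇒ 19 (ring A, C2–C3 bond, by dirhodium carbene insertion into an OCH2Ar C–H bond) ⇒ ketone 17 ⇒ lithiated ring B bromide 12 + aldehyde 14.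
4. 12 ⇒ 10 (ring B by the same insertion with the enantiomeric catalyst, then C2 epimerisation) ⇒ aldehyde 4 + 3,5-dimethoxyphenyl Grignard reagent; 4 and 14 both come from 4-bromo-2,6-difluorobenzaldehyde by SNAr.
5. Ring order: ring B (step 7), then ring A (step 14).

Key step: step 14

Assumption: one enantiomer of Rh2(PTAD)4 is taken to give the 3R sense at the new diarylmethine carbon and the other the 3S sense; the enantiomer for each of steps 7 and 14 is chosen by trial.

**Route**

Step 1
Reactants: 1 4-bromo-2,6-difluorobenzaldehyde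
Product: 2 4-bromo-2-fluoro-6-methoxybenzaldehyde
Conditions: NaOMe (1.05 equiv), MeOH/THF, 0 °C → rt
Reagents that add atoms: sodium methoxide, [Na+].[O-]C
Why: Nucleophilic aromatic substitution (SNAr) of a fluoride activated by the ortho formyl group; the methoxy group introduced deactivates the ring, so the second fluoride should stay.

Step 2
Reactants: 2 4-bromo-2-fluoro-6-methoxybenzaldehyde; 3 3,4-dimethoxybenzyl alcohol
Product: 4 4-bromo-2-[(3,4-dimethoxybenzyl)oxy]-6-methoxybenzaldehyde
Conditions: 3, NaH, THF/DMF, 0 °C → 40 °C (alkoxide preformed and added slowly)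
Reagents that add atoms: none
Why: Second SNAr, in which the preformed sodium benzyl oxide displaces the remaining ortho fluoride; fluoride is a far better leaving group than the para bromide in this addition–elimination, so the bromide should survive.

Step 3
Reactants: 4 4-bromo-2-[(3,4-dimethoxybenzyl)oxy]-6-methoxybenzaldehyde; 5 1-bromo-3,5-dimethoxybenzene
Product: 7 [4-bromo-2-(3,4-dimethoxybenzyloxy)-6-methoxyphenyl](3,5-dimethoxyphenyl)methanol (racemic), via 3,5-dimethoxyphenylmagnesium bromide 6 (not isolated)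
Conditions: 5, Mg, THF, reflux; then 4, THF, 0 °C; aq NH4Cl
Reagents that add atoms: none
Why: Grignard addition to the aldehyde; the aryl bromide of 4 does not exchange with an arylmagnesium halide at 0 °C, and the carbinol centre is formed racemic because it is removed by oxidation in step 4.

Step 4
Reactants: 7 [4-bromo-2-(3,4-dimethoxybenzyloxy)-6-methoxyphenyl](3,5-dimethoxyphenyl)methanol
Product: 8 [4-bromo-2-(3,4-dimethoxybenzyloxy)-6-methoxyphenyl](3,5-dimethoxyphenyl)methanone
Conditions: Dess–Martin periodinane, pyridine, CH2Cl2, 0 °C → rt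
Reagents that add atoms: none
Why: Dess–Martin oxidation of a secondary benzhydrol under buffered, nearly neutral conditions, which should avoid ionisation of the electron-rich diarylmethanol and leave the benzyl ether and aryl bromide untouched.

Step 5
Reactants: 8 [4-bromo-2-(3,4-dimethoxybenzyloxy)-6-methoxyphenyl](3,5-dimethoxyphenyl)methanone
Product: 9 hydrazone of ketone 8 (E/Z mixture)
Conditions: N2H4·H2O (excess), AcOH (cat.), EtOH, 90 °C, sealed tube
Reagents that add atoms: hydrazine (used as the hydrate), NN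
Why: Acid-catalysed hydrazone condensation; excess hydrazine and heat are used because two ortho alkoxy groups shield the carbonyl, and the excess also suppresses azine formation.

Step 6
Reactants: 9 hydrazone of ketone 8
Product: 10 [4-bromo-2-(3,4-dimethoxybenzyloxy)-6-methoxyphenyl](3,5-dimethoxyphenyl)diazomethane
Conditions: activated MnO2, CH2Cl2, 0 °C; filtered through Celite, concentrated cold and used at once
Reagents that add atoms: none
Why: Dehydrogenation of an N-unsubstituted hydrazone to the diaryldiazomethane by MnO2; the two ortho substituents should slow bimolecular azine formation.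

Step 7
Reactants: 10 [4-bromo-2-(3,4-dimethoxybenzyloxy)-6-methoxyphenyl](3,5-dimethoxyphenyl)diazomethane
Product: 11 (2R,3S)-6-bromo-2-(3,4-dimethoxyphenyl)-3-(3,5-dimethoxyphenyl)-4-methoxy-2,3-dihydrobenzofuran (ring B, cis)
Conditions: Rh2(PTAD)4 (1 mol%) of the handedness that delivers (2R,3S)-11, CH2Cl2, 0 °C → rt
Reagents that add atoms: none
Why: Dirhodium-catalysed intramolecular 1,5 C–H insertion of a diaryl (donor/donor) carbene into the benzylic OCH2 group, which is a far better hydride donor than the methoxy C–H bonds; C3 (S) is set by the chiral carboxylate ligands and C2 comes out cis through the compact insertion transition state.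

Step 8
Reactants: 11 (2R,3S)-6-bromo-2-(3,4-dimethoxyphenyl)-3-(3,5-dimethoxyphenyl)-4-methoxy-2,3-dihydrobenzofuran
Product: 12 (2S,3S)-6-bromo-2-(3,4-dimethoxyphenyl)-3-(3,5-dimethoxyphenyl)-4-methoxy-2,3-dihydrobenzofuran (ring B, trans)
Conditions: TFA, CH2Cl2, 0 °C → rt
Reagents that add atoms: none
Why: Acid-mediated epimerisation: reversible heterolysis of the O1–C2 bond gives a 4-alkoxybenzylic cation that is recaptured by the tethered phenol oxygen, so C2 should equilibrate to the more stable trans (2S) configuration while C3 is not involved.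

Step 9
Reactants: 1 4-bromo-2,6-difluorobenzaldehyde; 13 4-methoxybenzyl alcohol
Product: 14 4-bromo-2,6-bis[(4-methoxybenzyl)oxy]benzaldehyde
Conditions: 13 (2.3 equiv), NaH, THF/DMF, 0 °C → 50 °C
Reagents that add atoms: none
Why: Double SNAr of both ortho fluorides by sodium 4-methoxybenzyl oxide; the formyl group activates both positions and the second, slower substitution is driven by excess alkoxide and gentle warming.

Step 10
Reactants: 12 (2S,3S)-6-bromo-2-(3,4-dimethoxyphenyl)-3-(3,5-dimethoxyphenyl)-4-methoxy-2,3-dihydrobenzofuran; 14 4-bromo-2,6-bis[(4-methoxybenzyl)oxy]benzaldehyde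
Product: 16 [4-bromo-2,6-bis(4-methoxybenzyloxy)phenyl][(2S,3S)-2-(3,4-dimethoxyphenyl)-3-(3,5-dimethoxyphenyl)-4-methoxy-2,3-dihydrobenzofuran-6-yl]methanol (both carbinol epimers), via ring B aryllithium 15 (not isolated)
Conditions: 12, n-BuLi, THF, −78 °C; then 14, −78 → −20 °C; aq NH4Cl
Reagents that add atoms: none
Why: Bromine–lithium exchange followed by 1,2-addition to the aldehyde, which at −78 °C should be much faster than exchange with the aryl bromide of 14; the new carbinol centre forms without control and is removed by oxidation in step 11.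

Step 11
Reactants: 16 diarylmethanol
Product: 17 [4-bromo-2,6-bis(4-methoxybenzyloxy)phenyl][(2S,3S)-2-(3,4-dimethoxyphenyl)-3-(3,5-dimethoxyphenyl)-4-methoxy-2,3-dihydrobenzofuran-6-yl]methanone
Conditions: Dess–Martin periodinane, pyridine, CH2Cl2, 0 °C → rt
Reagents that add atoms: none
Why: Dess–Martin oxidation of the secondary diarylmethanol; the buffered conditions should spare the 4-methoxybenzyl ethers and the ring B stereocentres.

Step 12
Reactants: 17 diaryl ketone
Product: 18 hydrazone of ketone 17 (E/Z mixture)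
Conditions: N2H4·H2O (excess), AcOH (cat.), n-BuOH, 110 °C
Reagents that add atoms: hydrazine (used as the hydrate), NN
Why: Hydrazone condensation as in step 5; the ketone aryl of ring B carries no ortho substituent, so the carbonyl remains reachable from that side, and nothing else in the molecule reacts with hydrazine.

Step 13
Reactants: 18 hydrazone of ketone 17
Product: 19 [4-bromo-2,6-bis(4-methoxybenzyloxy)phenyl][(2S,3S)-2-(3,4-dimethoxyphenyl)-3-(3,5-dimethoxyphenyl)-4-methoxy-2,3-dihydrobenzofuran-6-yl]diazomethane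
Conditions: activated MnO2, CH2Cl2, 0 °C; filtered through Celite, concentrated cold and used at once
Reagents that add atoms: none
Why: MnO2 dehydrogenation of the hydrazone to the diaryldiazomethane, as in step 6; the two flanking 4-methoxybenzyloxy groups should protect the diazo carbon from dimerisation.

Step 14
Reactants: 19 diaryldiazomethane
Product: 20 (2S,3R)-6-bromo-3-[(2S,3S)-2-(3,4-dimethoxyphenyl)-3-(3,5-dimethoxyphenyl)-4-methoxy-2,3-dihydrobenzofuran-6-yl]-4-(4-methoxybenzyloxy)-2-(4-methoxyphenyl)-2,3-dihydrobenzofuran (ring A, cis)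
Conditions: Rh2(PTAD)4 [dirhodium tetrakis(N-phthaloyl-adamantylglycinate)] (1–2 mol%) of the handedness that leads to the 3R sense in ring A, CH2Cl2, 0 °C → rt
Reagents that add atoms: none
Why: Rh2(PTAD)4 takes N2 from 19 to give a dirhodium carbene flanked by two aryl groups, which inserts into a benzylic C–H bond of one ortho OCH2Ar group through a concerted, hydride-transfer-like three-centre transition state; the closest known reaction type is the dirhodium-catalysed enantioselective intramolecular C–H insertion of diaryl carbenes into benzyl ethers to give 2,3-diaryl-2,3-dihydrobenzofurans. Ring A closes by 1,5-insertion, its five atoms being the carbene carbon (C3), C3a, C7a, O1 and the former benzylic carbon (C2), and the bond formed is C2–C3. C3 (R) is set by the chiral carboxylate ligands, which select the carbene face, while the ring B stereocentres lie beyond the C6 aryl carbon and should not override the catalyst; C2 is set relative to C3 by the compact transition state, which should give the cis (2S) isomer that step 15 corrects. The step needs site selectivity for the OCH2 hydrogens over methoxy C–H bonds, arene addition and azine formation: the 4-methoxyphenyl group makes the benzylic hydrogen the best hydride donor, the two ortho ether groups are identical so that either gives the same product and the other remains as protection of the C4 oxygen, and the weakly electrophilic, sterically shielded carbene should resist dimerisation.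

Step 15
Reactants: 20 ring A insertion product (cis)
Product: 22 (2R,3R)-6-bromo-3-[(2S,3S)-2-(3,4-dimethoxyphenyl)-3-(3,5-dimethoxyphenyl)-4-methoxy-2,3-dihydrobenzofuran-6-yl]-2-(4-methoxyphenyl)-2,3-dihydrobenzofuran-4-ol (ring A, trans), via cis phenol 21 (not isolated)
Conditions: TFA, C6HMe5 (5 equiv), CH2Cl2, 0 °C → rt
Reagents that add atoms: none
Why: Acidolysis removes the 4-methoxybenzyl ether (its cation is trapped by pentamethylbenzene, too hindered to intercept the ring-opened species), and reversible O1–C2 heterolysis to the 4-methoxybenzylic cation followed by reclosure should set C2 to the thermodynamic trans (2R) configuration; after ring opening the two phenolic oxygens are equivalent by rotation, so either closes to the same product, and C3 is not involved.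

Step 16
Reactants: 22 trans bromophenol; 23 4-methoxystyrene
Product: 24 (2R,3R)-3-[(2S,3S)-2-(3,4-dimethoxyphenyl)-3-(3,5-dimethoxyphenyl)-4-methoxy-2,3-dihydrobenzofuran-6-yl]-2-(4-methoxyphenyl)-6-[(E)-4-methoxystyryl]-2,3-dihydrobenzofuran-4-ol
Conditions: 23, Pd(OAc)2 (5 mol%), P(o-tol)3, Et3N, DMF, 100 °C
Reagents that add atoms: none
Why: Mizoroki–Heck coupling of the aryl bromide with the terminal styrene; syn insertion and syn β-hydride elimination should give the E-stilbene, and the free phenol and both dihydrobenzofurans tolerate the basic conditions.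

Step 17
Reactants: 24 heptamethyl ether
Product: 25 (2R,3R)-3-[(2S,3S)-2-(3,4-dihydroxyphenyl)-3-(3,5-dihydroxyphenyl)-4-hydroxy-2,3-dihydrobenzofuran-6-yl]-2-(4-hydroxyphenyl)-6-[(E)-4-hydroxystyryl]-2,3-dihydrobenzofuran-4-ol (target, CNP0107857.3)
Conditions: BBr3 (excess), CH2Cl2, −78 °C → rt; then MeOH, H2O
Reagents that add atoms: none
Why: Lewis-acid cleavage of all seven aryl methyl ethers by BBr3; both dihydrobenzofurans are already trans, the thermodynamic arrangement, so any reversible O1–C2 opening should return the same configuration.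

**Compound list**

1 | 4-bromo-2,6-difluorobenzaldehyde | O=Cc1c(F)cc(Br)cc1F | starting material
2 | 4-bromo-2-fluoro-6-methoxybenzaldehyde | COc1cc(Br)cc(F)c1C=O | intermediate
3 | 3,4-dimethoxybenzyl alcohol | COc1ccc(CO)cc1OC | starting material
4 | 4-bromo-2-[(3,4-dimethoxybenzyl)oxy]-6-methoxybenzaldehyde | COc1ccc(COc2cc(Br)cc(OC)c2C=O)cc1OC | intermediate
5 | 1-bromo-3,5-dimethoxybenzene | COc1cc(Br)cc(OC)c1 | starting material
6 | 3,5-dimethoxyphenylmagnesium bromide (not isolated) | COc1cc([Mg]Br)cc(OC)c1 | intermediate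
7 | [4-bromo-2-(3,4-dimethoxybenzyloxy)-6-methoxyphenyl](3,5-dimethoxyphenyl)methanol, racemic | COc1ccc(COc2cc(Br)cc(OC)c2C(O)c2cc(OC)cc(OC)c2)cc1OC | intermediate
8 | [4-bromo-2-(3,4-dimethoxybenzyloxy)-6-methoxyphenyl](3,5-dimethoxyphenyl)methanone | COc1ccc(COc2cc(Br)cc(OC)c2C(=O)c2cc(OC)cc(OC)c2)cc1OC | intermediate
9 | hydrazone of ketone 8 | COc1ccc(COc2cc(Br)cc(OC)c2C(=NN)c2cc(OC)cc(OC)c2)cc1OC | intermediate
10 | [4-bromo-2-(3,4-dimethoxybenzyloxy)-6-methoxyphenyl](3,5-dimethoxyphenyl)diazomethane | COc1ccc(COc2cc(Br)cc(OC)c2C(=[N+]=[N-])c2cc(OC)cc(OC)c2)cc1OC | intermediate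
11 | (2R,3S)-6-bromo-2-(3,4-dimethoxyphenyl)-3-(3,5-dimethoxyphenyl)-4-methoxy-2,3-dihydrobenzofuran (ring B, cis) | Brc1cc(OC)c2c(c1)O[C@@H](c1ccc(OC)c(OC)c1)[C@H]2c1cc(OC)cc(OC)c1 | intermediate
12 | (2S,3S)-6-bromo-2-(3,4-dimethoxyphenyl)-3-(3,5-dimethoxyphenyl)-4-methoxy-2,3-dihydrobenzofuran (ring B, trans) | Brc1cc(OC)c2c(c1)O[C@H](c1ccc(OC)c(OC)c1)[C@H]2c1cc(OC)cc(OC)c1 | intermediate
13 | 4-methoxybenzyl alcohol | COc1ccc(CO)cc1 | starting material
14 | 4-bromo-2,6-bis[(4-methoxybenzyl)oxy]benzaldehyde | COc1ccc(COc2cc(Br)cc(OCc3ccc(OC)cc3)c2C=O)cc1 | intermediate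
15 | ring B aryllithium, (2S,3S)-2-(3,4-dimethoxyphenyl)-3-(3,5-dimethoxyphenyl)-4-methoxy-2,3-dihydrobenzofuran-6-yllithium (not isolated) | [Li]c1cc(OC)c2c(c1)O[C@H](c1ccc(OC)c(OC)c1)[C@H]2c1cc(OC)cc(OC)c1 | intermediate
16 | [4-bromo-2,6-bis(4-methoxybenzyloxy)phenyl][(2S,3S)-2-(3,4-dimethoxyphenyl)-3-(3,5-dimethoxyphenyl)-4-methoxy-2,3-dihydrobenzofuran-6-yl]methanol, both carbinol epimers | COc1ccc(COc2cc(Br)cc(OCc3ccc(OC)cc3)c2C(O)c2cc(OC)c3c(c2)O[C@H](c2ccc(OC)c(OC)c2)[C@H]3c2cc(OC)cc(OC)c2)cc1 | intermediate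
17 | [4-bromo-2,6-bis(4-methoxybenzyloxy)phenyl][(2S,3S)-2-(3,4-dimethoxyphenyl)-3-(3,5-dimethoxyphenyl)-4-methoxy-2,3-dihydrobenzofuran-6-yl]methanone | COc1ccc(COc2cc(Br)cc(OCc3ccc(OC)cc3)c2C(=O)c2cc(OC)c3c(c2)O[C@H](c2ccc(OC)c(OC)c2)[C@H]3c2cc(OC)cc(OC)c2)cc1 | intermediate
18 | hydrazone of ketone 17 | COc1ccc(COc2cc(Br)cc(OCc3ccc(OC)cc3)c2C(=NN)c2cc(OC)c3c(c2)O[C@H](c2ccc(OC)c(OC)c2)[C@H]3c2cc(OC)cc(OC)c2)cc1 | intermediate
19 | [4-bromo-2,6-bis(4-methoxybenzyloxy)phenyl][(2S,3S)-2-(3,4-dimethoxyphenyl)-3-(3,5-dimethoxyphenyl)-4-methoxy-2,3-dihydrobenzofuran-6-yl]diazomethane (key-step precursor) | COc1ccc(COc2cc(Br)cc(OCc3ccc(OC)cc3)c2C(=[N+]=[N-])c2cc(OC)c3c(c2)O[C@H](c2ccc(OC)c(OC)c2)[C@H]3c2cc(OC)cc(OC)c2)cc1 | intermediate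
20 | (2S,3R)-6-bromo-3-[(2S,3S)-2-(3,4-dimethoxyphenyl)-3-(3,5-dimethoxyphenyl)-4-methoxy-2,3-dihydrobenzofuran-6-yl]-4-(4-methoxybenzyloxy)-2-(4-methoxyphenyl)-2,3-dihydrobenzofuran (key-step product, ring A cis) | Brc1cc(OCc2ccc(OC)cc2)c2c(c1)O[C@H](c1ccc(OC)cc1)[C@@H]2c1cc(OC)c2c(c1)O[C@H](c1ccc(OC)c(OC)c1)[C@H]2c1cc(OC)cc(OC)c1 | intermediate
21 | (2S,3R)-6-bromo-3-[(2S,3S)-2-(3,4-dimethoxyphenyl)-3-(3,5-dimethoxyphenyl)-4-methoxy-2,3-dihydrobenzofuran-6-yl]-2-(4-methoxyphenyl)-2,3-dihydrobenzofuran-4-ol (cis phenol, not isolated) | Brc1cc(O)c2c(c1)O[C@H](c1ccc(OC)cc1)[C@@H]2c1cc(OC)c2c(c1)O[C@H](c1ccc(OC)c(OC)c1)[C@H]2c1cc(OC)cc(OC)c1 | intermediate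
22 | (2R,3R)-6-bromo-3-[(2S,3S)-2-(3,4-dimethoxyphenyl)-3-(3,5-dimethoxyphenyl)-4-methoxy-2,3-dihydrobenzofuran-6-yl]-2-(4-methoxyphenyl)-2,3-dihydrobenzofuran-4-ol (ring A trans) | Brc1cc(O)c2c(c1)O[C@@H](c1ccc(OC)cc1)[C@@H]2c1cc(OC)c2c(c1)O[C@H](c1ccc(OC)c(OC)c1)[C@H]2c1cc(OC)cc(OC)c1 | intermediate
23 | 4-methoxystyrene | C=Cc1ccc(OC)cc1 | starting material
24 | (2R,3R)-3-[(2S,3S)-2-(3,4-dimethoxyphenyl)-3-(3,5-dimethoxyphenyl)-4-methoxy-2,3-dihydrobenzofuran-6-yl]-2-(4-methoxyphenyl)-6-[(E)-4-methoxystyryl]-2,3-dihydrobenzofuran-4-ol | COc1ccc(/C=C/c2cc(O)c3c(c2)O[C@@H](c2ccc(OC)cc2)[C@@H]3c2cc(OC)c3c(c2)O[C@H](c2ccc(OC)c(OC)c2)[C@H]3c2cc(OC)cc(OC)c2)cc1 | intermediate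
25 | (2R,3R)-3-[(2S,3S)-2-(3,4-dihydroxyphenyl)-3-(3,5-dihydroxyphenyl)-4-hydroxy-2,3-dihydrobenzofuran-6-yl]-2-(4-hydroxyphenyl)-6-[(E)-4-hydroxystyryl]-2,3-dihydrobenzofuran-4-ol | Oc1ccc(/C=C/c2cc(O)c3c(c2)O[C@@H](c2ccc(O)cc2)[C@@H]3c2cc(O)c3c(c2)O[C@H](c2ccc(O)c(O)c2)[C@H]3c2cc(O)cc(O)c2)cc1 | target

**Step count**

Total: 17 steps. Longest linear sequence: 16 steps (steps 1–8, then 10–17); step 9 is a one-step branch.

**Steps most likely to fail**

1. Step 14 (key step). The diazo carbon sits between two ortho ether groups, so carbene formation at dirhodium may be slow and the diazo compound may instead be lost to azine or alkene dimers. The catalyst may also fail to control the carbene face against the large chiral ring B substituent. The fallback sets out from ketone 17 and comes back at 22. 4-Methoxybenzylmagnesium chloride is added to 17 (THF, 0 °C) to give the tertiary alcohol F1. Treatment of F1 with TFA and pentamethylbenzene in CH2Cl2 should dehydrate it and remove both 4-methoxybenzyl ethers to give the triarylethene bisphenol F2, which is not isolated. Acid-catalysed intramolecular hydroalkoxylation of F2 (protonation of the alkene to the 4-methoxybenzylic cation, capture by either equivalent phenol oxygen) should then close ring A as the trans isomer under thermodynamic control. The absolute sense of ring A is not controlled in this sequence, so 22 should form together with its (2S,3S)-ring A diastereomer F3; the two are diastereomers because ring B is already fixed, and are separated by chromatography.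

2. Step 12. Condensation of hydrazine at a carbonyl flanked by two 4-methoxybenzyloxy groups may stall or stop at partial conversion. The fallback builds the C=N bond by carbon–carbon bond formation instead; it sets out from aldehyde 14 and comes back at hydrazone 18, bypassing 16 and 17. Aldehyde 14 is converted with I2 and aqueous NH3 in THF into 4-bromo-2,6-bis[(4-methoxybenzyl)oxy]benzonitrile F4. The ring B aryllithium 15 (from 12 and n-BuLi, THF, −78 °C) is added to F4 and the mixture quenched with methanol to give the N–H ketimine F5. Exchange of F5 with hydrazine hydrate and catalytic AcOH in EtOH (transimination with loss of ammonia) should give 18.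

3. Step 17. Cleavage of seven methyl ethers may stay incomplete, and the Lewis acid may trigger cationic cyclisation or oligomerisation of the electron-rich stilbene. The fallback removes the methyl ethers before the stilbene exists; it sets out from 22 and comes back at target 25. BBr3 in CH2Cl2 converts 22 into the heptaphenol bromide F6. Acetylation (Ac2O, pyridine) gives the heptaacetate F7. Heck coupling of F7 with commercial 4-acetoxystyrene (Pd(OAc)2, P(o-tol)3, Et3N, DMF) gives the octaacetate F8. Mild methanolysis of F8 (catalytic K2CO3, degassed MeOH) should release 25.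

**Further compounds**

F1 | step 14 | 1-[4-bromo-2,6-bis(4-methoxybenzyloxy)phenyl]-1-[(2S,3S)-2-(3,4-dimethoxyphenyl)-3-(3,5-dimethoxyphenyl)-4-methoxy-2,3-dihydrobenzofuran-6-yl]-2-(4-methoxyphenyl)ethanol | COc1ccc(CC(O)(c2c(OCc3ccc(OC)cc3)cc(Br)cc2OCc2ccc(OC)cc2)c2cc(OC)c3c(c2)O[C@H](c2ccc(OC)c(OC)c2)[C@H]3c2cc(OC)cc(OC)c2)cc1
F2 | step 14 | 5-bromo-2-{1-[(2S,3S)-2-(3,4-dimethoxyphenyl)-3-(3,5-dimethoxyphenyl)-4-methoxy-2,3-dihydrobenzofuran-6-yl]-2-(4-methoxyphenyl)ethenyl}benzene-1,3-diol (triarylethene bisphenol) | COc1ccc(C=C(c2c(O)cc(Br)cc2O)c2cc(OC)c3c(c2)O[C@H](c2ccc(OC)c(OC)c2)[C@H]3c2cc(OC)cc(OC)c2)cc1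
F3 | step 14 | (2S,3S)-6-bromo-3-[(2S,3S)-2-(3,4-dimethoxyphenyl)-3-(3,5-dimethoxyphenyl)-4-methoxy-2,3-dihydrobenzofuran-6-yl]-2-(4-methoxyphenyl)-2,3-dihydrobenzofuran-4-ol (ring A diastereomer of 22) | Brc1cc(O)c2c(c1)O[C@H](c1ccc(OC)cc1)[C@H]2c1cc(OC)c2c(c1)O[C@H](c1ccc(OC)c(OC)c1)[C@H]2c1cc(OC)cc(OC)c1
F4 | step 12 | 4-bromo-2,6-bis[(4-methoxybenzyl)oxy]benzonitrile | COc1ccc(COc2cc(Br)cc(OCc3ccc(OC)cc3)c2C#N)cc1
F5 | step 12 | N–H ketimine of ketone 17 | COc1ccc(COc2cc(Br)cc(OCc3ccc(OC)cc3)c2C(=N)c2cc(OC)c3c(c2)O[C@H](c2ccc(OC)c(OC)c2)[C@H]3c2cc(OC)cc(OC)c2)cc1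
F6 | step 17 | (2R,3R)-6-bromo-3-[(2S,3S)-2-(3,4-dihydroxyphenyl)-3-(3,5-dihydroxyphenyl)-4-hydroxy-2,3-dihydrobenzofuran-6-yl]-2-(4-hydroxyphenyl)-2,3-dihydrobenzofuran-4-ol (heptaphenol bromide) | Brc1cc(O)c2c(c1)O[C@@H](c1ccc(O)cc1)[C@@H]2c1cc(O)c2c(c1)O[C@H](c1ccc(O)c(O)c1)[C@H]2c1cc(O)cc(O)c1
F7 | step 17 | heptaacetate of F6 | Brc1cc(OC(C)=O)c2c(c1)O[C@@H](c1ccc(OC(C)=O)cc1)[C@@H]2c1cc(OC(C)=O)c2c(c1)O[C@H](c1ccc(OC(C)=O)c(OC(C)=O)c1)[C@H]2c1cc(OC(C)=O)cc(OC(C)=O)c1
F8 | step 17 | octaacetate of target 25 | CC(=O)Oc1ccc(/C=C/c2cc(OC(C)=O)c3c(c2)O[C@@H](c2ccc(OC(C)=O)cc2)[C@@H]3c2cc(OC(C)=O)c3c(c2)O[C@H](c2ccc(OC(C)=O)c(OC(C)=O)c2)[C@H]3c2cc(OC(C)=O)cc(OC(C)=O)c2)cc1
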